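The aroyl carbonyl and ring A (C1–C2–C3–C4–C5–C9) unfold into a straight chain of four carbonyl groups in 1,3,5,7-relationship. C8 of ring B sits β to the carbon substituent on C7, so a formyl group on C7 makes C7=C8 a Michael acceptor. Cutting C3–C4 and C1–C8 opens both rings to an acyclic triketo trifluoroethyl ester. Its only stereocentre is quaternary C5, and it carries an (E)-tetrasubstituted enal. One base treatment closes ring A by Claisen acylation and ring B by conjugate addition, relaying C5 to C1, C8 and C7. The endo formyl group is then homologated to the third prenyl group.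

Key step: step 18

**Conventions**
- C1 is the bridgehead next to C8, C2 a ketone, C3 the aroyl-bearing carbon, C4 the enol carbon and C5 the second bridgehead. C6 is CH2, C7 is CH, C8 is C(CH3)(homoprenyl) and C9 is the bridging ketone.
- Ring B is C1–C8–C7–C6–C5–C9. "Endo" means on the side of the C2–C3–C4 bridge.
- Prenyl = 3-methylbut-2-enyl, homoprenyl = 4-methylpent-3-enyl, TIPS = triisopropylsilyl.

**Assumption**
- The cinchonidinium salt of step 10 is taken to deliver (R)-20. Should it favour the antipode, the pseudoenantiomeric cinchoninium salt is used.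

**Design notes**
- (a) The C1 prenyl group is installed before C5 is quaternised, so no regioselective prenylation of a polyketone is needed.
- (b) The formyl carbon and the aryl ketone travel as dioxolanes. Once the activated ester is present there is therefore no hydride reduction and no free primary δ-hydroxy ester. The secondary alcohol of 29 is oxidised at once.
- (c) An electrophilic or radical CH2 on the endo face would lie over the nucleophilic C3/C4–O enol and close extra rings. The formyl group is therefore extended by Wittig chemistry only.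
- (d) C5 is (R) in the open-chain compounds and (S) in 32–37. The spatial arrangement is unchanged; only the CIP ranks of C4 and C9 swap.
- (e) The enal must be (E), with homoprenyl cis to C6, to give (8R).

Step 1
Reactants: 1 5-bromo-2-methylpent-2-ene; 2 methyl but-2-ynoate
Product: 6 methyl (2Z)-2-iodo-3,7-dimethylocta-2,6-dienoate, via homoprenylmagnesium bromide 3 (not isolated), via homoprenylcopper 4 (not isolated), via alkenylcopper adduct 5 (not isolated)
Conditions: 1, Mg, THF; CuBr·SMe2, THF, −40 °C; 2, −78 °C; I2 in THF, −78 °C; aq. Na2S2O3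
Reagents that add atoms: iodine II; magnesium [Mg] and CuBr·SMe2 [Cu]Br.CSC (atoms only in 3–5)
Why: Syn carbocupration of the ynoate puts homoprenyl on the β-carbon and copper on the α-carbon on the same side, and iodinolysis at −78 °C, below the temperature at which the α-cuprio ester isomerises through its allenolate, replaces copper with retention, so iodine (the future C6 site) is cis to homoprenyl.

Step 2
Reactants: 6 methyl (2Z)-2-iodo-3,7-dimethylocta-2,6-dienoate
Product: 7 (2Z)-2-iodo-3,7-dimethylocta-2,6-dien-1-ol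
Conditions: i-Bu2AlH (2.2 equiv), CH2Cl2, −78 °C; aq. potassium sodium tartrate
Reagents that add atoms: none
Why: 1,2-Reduction of an enoate to the allylic alcohol with i-Bu2AlH leaves the alkenyl iodide and the double-bond geometry untouched at low temperature.

Step 3
Reactants: 7 (2Z)-2-iodo-3,7-dimethylocta-2,6-dien-1-ol
Product: 8 (2Z)-2-iodo-3,7-dimethylocta-2,6-dienal
Conditions: MnO2, CH2Cl2, rt
Reagents that add atoms: none
Why: Manganese dioxide oxidation of an allylic alcohol is neutral and heterogeneous and keeps the alkene geometry.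

Step 4
Reactants: 8 (2Z)-2-iodo-3,7-dimethylocta-2,6-dienal
Product: 9 2-[(1Z)-1-iodo-2,6-dimethylhepta-1,5-dienyl]-1,3-dioxolane
Conditions: Me3SiOCH2CH2OSiMe3, Me3SiOTf (cat.), CH2Cl2, −78 → −20 °C; pyridine quench
Reagents that add atoms: 1,2-bis(trimethylsilyloxy)ethane C[Si](C)(C)OCCO[Si](C)(C)C
Why: Silyl-triflate-catalysed acetalisation with the bis-silyl ether of glycol is aprotic and cold, so the enal is masked without migration or isomerisation of the tetrasubstituted double bond.

Step 5
Reactants: 9 2-[(1Z)-1-iodo-2,6-dimethylhepta-1,5-dienyl]-1,3-dioxolane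
Product: 11 (2E)-2-(1,3-dioxolan-2-yl)-3,7-dimethylocta-2,6-dien-1-ol, via alkenyllithium 10 (not isolated)
Conditions: t-BuLi (2.1 equiv), Et2O, −78 °C; monomeric CH2O in THF, −78 °C; H2O
Reagents that add atoms: formaldehyde C=O; tert-butyllithium [Li]C(C)(C)C (lithium only in 10)
Why: Iodine–lithium exchange gives a configurationally stable alkenyllithium that adds to formaldehyde with retention before β-elimination of an acetal oxygen can set in, so the new CH2OH (C6) is cis to homoprenyl.

Step 6
Reactants: 11 (2E)-2-(1,3-dioxolan-2-yl)-3,7-dimethylocta-2,6-dien-1-ol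
Product: 12 2-[(2Z)-1-bromo-3,7-dimethylocta-2,6-dien-2-yl]-1,3-dioxolane
Conditions: CBr4, PPh3, 2,6-lutidine, CH2Cl2, −20 °C
Reagents that add atoms: carbon tetrabromide BrC(Br)(Br)Br
Why: Appel bromination of a primary allylic alcohol under buffered conditions proceeds by direct SN2 displacement, because transposition would have to form a tertiary bromide.

Step 7
Reactants: 13 2,2,6-trimethyl-1,3-dioxin-4-one; 14 1-bromo-3-methylbut-2-ene
Product: 16 2,2-dimethyl-6-(4-methylpent-3-enyl)-1,3-dioxin-4-one, via lithium dienolate 15 (not isolated)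
Conditions: LiN(i-Pr)2, THF/DMPU, −78 °C; 14, −78 → −30 °C
Reagents that add atoms: lithium diisopropylamide CC(C)N([Li])C(C)C (lithium only in 15)
Why: γ-Alkylation of the extended dioxinone dienolate (vinylogous enolate alkylation) places the prenyl group on the future C1 while no other acidic site exists.

Step 8
Reactants: 16 2,2-dimethyl-6-(4-methylpent-3-enyl)-1,3-dioxin-4-one
Product: 18 2,2,2-trifluoroethyl 7-methyl-3-oxooct-6-enoate, via acylketene 17 (not isolated)
Conditions: CF3CH2OH (5 equiv), toluene, 110 °C, sealed tube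
Reagents that add atoms: 2,2,2-trifluoroethanol OCC(F)(F)F
Why: Thermal retro-hetero-Diels–Alder loss of acetone gives an acylketene that trifluoroethanol traps irreversibly, the standard entry to activated β-keto esters.

Step 9
Reactants: 18 2,2,2-trifluoroethyl 7-methyl-3-oxooct-6-enoate; 14 1-bromo-3-methylbut-2-ene
Product: 19 2,2,2-trifluoroethyl 7-methyl-2-(3-methylbut-2-enyl)-3-oxooct-6-enoate (racemic)
Conditions: K2CO3, acetone, rt
Reagents that add atoms: none
Why: Classical C-alkylation of a β-keto ester enolate with an allylic bromide; the new centre is racemic and is planarised again in step 10.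

Step 10
Reactants: 19 2,2,2-trifluoroethyl 7-methyl-2-(3-methylbut-2-enyl)-3-oxooct-6-enoate; 12 2-[(2Z)-1-bromo-3,7-dimethylocta-2,6-dien-2-yl]-1,3-dioxolane
Product: 20 2,2,2-trifluoroethyl (2R)-2-[(2E)-2-(1,3-dioxolan-2-yl)-3,7-dimethylocta-2,6-dienyl]-7-methyl-2-(3-methylbut-2-enyl)-3-oxooct-6-enoate
Conditions: O-allyl-N-(9-anthracenylmethyl)cinchonidinium bromide (10 mol %), solid Cs2CO3, toluene, −20 °C
Reagents that add atoms: none
Why: Asymmetric phase-transfer alkylation of an α-alkyl β-keto ester, in which the chiral ammonium cation shields one face of the planar enolate so that the allylic bromide is attacked (SN2) from the other and sets quaternary C5, while solid carbonate in toluene spares the activated ester.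

Step 11
Reactants: 21 3,4-dihydroxybenzoic acid
Product: 23 3,4-bis(triisopropylsilyloxy)benzoic acid, via tris-silylated ester 22 (not isolated)
Conditions: i-Pr3SiCl (3.3 equiv), imidazole, DMF, rt; then K2CO3, THF/MeOH/H2O, 0 °C; 1 M HCl to pH 4
Reagents that add atoms: chlorotriisopropylsilane CC(C)[Si](Cl)(C(C)C)C(C)C
Why: Exhaustive silylation followed by selective hydrolysis of the far more labile silyl ester gives the catechol-protected acid.

Step 12
Reactants: 23 3,4-bis(triisopropylsilyloxy)benzoic acid
Product: 25 ethyl 3-[3,4-bis(triisopropylsilyloxy)phenyl]-3-oxopropanoate, via acyl imidazole 24 (not isolated)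
Conditions: 1,1'-carbonyldiimidazole, THF, rt; then KO2CCH2CO2Et, MgCl2, Et3N, MeCN, rt; 1 M HCl work-up
Reagents that add atoms: potassium ethyl malonate CCOC(=O)CC(=O)[O-].[K+]; 1,1'-carbonyldiimidazole O=C(n1ccnc1)n1ccnc1 (atoms only in 24)
Why: Decarboxylative Claisen condensation, in which the magnesium enolate of a malonic half ester is acylated by the acyl imidazole and then loses CO2.

Step 13
Reactants: 25 ethyl 3-[3,4-bis(triisopropylsilyloxy)phenyl]-3-oxopropanoate
Product: 26 ethyl {2-[3,4-bis(triisopropylsilyloxy)phenyl]-1,3-dioxolan-2-yl}acetate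
Conditions: HOCH2CH2OH, p-TsOH·H2O (cat.), toluene, reflux, Dean–Stark trap
Reagents that add atoms: ethylene glycol OCCO
Why: Acid-catalysed ketalisation with azeotropic removal of water takes away the acidity of the future C3 for the coupling, and aryl TIPS ethers tolerate the acid.

Step 14
Reactants: 26 ethyl {2-[3,4-bis(triisopropylsilyloxy)phenyl]-1,3-dioxolan-2-yl}acetate
Product: 27 {2-[3,4-bis(triisopropylsilyloxy)phenyl]-1,3-dioxolan-2-yl}acetaldehyde
Conditions: i-Bu2AlH (1.05 equiv), toluene, −78 °C; MeOH, then aq. potassium sodium tartrate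
Reagents that add atoms: none
Why: Partial reduction of an ester with i-Bu2AlH stops at the aldehyde stage because the tetrahedral aluminium intermediate, chelated by a ketal oxygen, survives at −78 °C until the quench.

Step 15
Reactants: 20 quaternary β-keto ester; 27 {2-[3,4-bis(triisopropylsilyloxy)phenyl]-1,3-dioxolan-2-yl}acetaldehyde
Product: 29 2,2,2-trifluoroethyl (2R)-6-{2-[3,4-bis(triisopropylsilyloxy)phenyl]-1,3-dioxolan-2-yl}-2-[(2E)-2-(1,3-dioxolan-2-yl)-3,7-dimethylocta-2,6-dienyl]-5-hydroxy-2,4-bis(3-methylbut-2-enyl)-3-oxohexanoate (mixture at C1 and C2), via lithium enolate 28 (not isolated)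
Conditions: 20, LiN(SiMe3)2 (1.1 equiv), THF, −78 °C; 27, −78 °C; AcOH in THF, −78 °C
Reagents that add atoms: lithium hexamethyldisilazide C[Si](C)(C)N([Li])[Si](C)(C)C (lithium only in 28)
Why: Directed aldol addition, in which the ketone can enolise only toward C1 because C5 is quaternary, the enolate adds to the aldehyde faster than it deprotonates it, the two new centres need no control because both are erased later, and the cold acid quench forestalls attack of the aldolate on the activated ester.

Step 16
Reactants: 29 aldol adduct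
Product: 30 2,2,2-trifluoroethyl (2R)-6-{2-[3,4-bis(triisopropylsilyloxy)phenyl]-1,3-dioxolan-2-yl}-2-[(2E)-2-(1,3-dioxolan-2-yl)-3,7-dimethylocta-2,6-dienyl]-2,4-bis(3-methylbut-2-enyl)-3,5-dioxohexanoate
Conditions: Dess–Martin periodinane, NaHCO3, CH2Cl2, 0 °C → rt
Reagents that add atoms: none
Why: Dess–Martin oxidation of a β-hydroxy ketone to the 1,3-diketone under buffered conditions leaves acetals, silyl ethers, the ester and the alkenes alone.

Step 17
Reactants: 30 bis-dioxolane diketone
Product: 31 2,2,2-trifluoroethyl (2R)-7-[3,4-bis(triisopropylsilyloxy)phenyl]-2-[(2E)-2-formyl-3,7-dimethylocta-2,6-dienyl]-2,4-bis(3-methylbut-2-enyl)-3,5,7-trioxoheptanoate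
Conditions: 1 M aq. HCl/THF, 0 °C → rt
Reagents that add atoms: water O
Why: Acid hydrolysis of an allylic acetal and an electron-rich aryl ketal, both of which ionise easily, unveils acceptor and donor together in one non-basic and non-redox operation, so the loaded chain meets no base before step 18.

Step 18
Reactants: 31 acyclic tetracarbonyl enal
Product: 33 (1S,5S,7S,8R)-3-[3,4-bis(triisopropylsilyloxy)benzoyl]-4-hydroxy-8-methyl-1,5-bis(3-methylbut-2-enyl)-8-(4-methylpent-3-enyl)-2,9-dioxobicyclo[3.3.1]non-3-ene-7-carbaldehyde (formyl endo), via monocyclic trione 32 (not isolated)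
Conditions: Cs2CO3 (3 equiv), 4 Å molecular sieves, MeCN (0.01 M), argon, −20 °C → rt; AcOH in THF, −20 °C
Reagents that add atoms: none
Why: Proposed new method: Cs2CO3 first ionises C3–H, the most acidic site because it lies between the aryl ketone and C2, this carbanion attacks the trifluoroethyl ester carbon C4 and expels trifluoroethoxide to give the lupulone-type trione 32, a second ionisation at C1 then lets the ring enolate add to C8 of the tethered enal, and the resulting aldehyde enolate is protonated by the trifluoroethanol and hydrogencarbonate formed on the way. The closest known reaction types are the Claisen cyclisation of 3,5,7-trioxo esters to acylphloroglucinol tautomers and the intramolecular Michael addition of dearomatised acylphloroglucinol enolates to β,β-disubstituted enals, whereas their merger in one flask on an open chain is without precedent. Ring A closes 6-exo-trig at the ester carbonyl and ring B closes 6-endo-trig at the C7=C8 bond. C1 is dictated by C5, since the C6–C7–C8 tether reaches C1 only on the ring face from which C6 departs; C8 is dictated by the (E)-enal geometry in a chair-like transition state that is staggered about C5–C6 and C1–C8 and turns the homoprenyl group (cis to C6) axial and the methyl group equatorial on ring B; C7 is dictated by proton delivery to the convex exo face of the exocyclic enolate, which leaves the formyl group endo above C2–C4. The step needs ring A to form before C1 attacks, which the acidity gap between C3–H and the hindered C1–H, the activated ester and the slow build-up of two adjacent quaternary carbons secure, while O-acylation, oxa-Michael addition and 1,2-addition of C1 to the formyl carbon are reversible and drain into the stabilised triketonate of 33. Low temperature, exclusion of water and a cold acetic acid quench are meant to keep the enal geometry before and the endo aldehyde after bond formation, and no electrophile able to engage the four isolated trisubstituted alkenes is present at any time.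

Step 19
Reactants: 33 bicyclic endo aldehyde
Product: 35 (1S,5S,7R,8R)-3-[3,4-bis(triisopropylsilyloxy)benzoyl]-4-hydroxy-8-methyl-1,5-bis(3-methylbut-2-enyl)-8-(4-methylpent-3-enyl)-7-(2-oxoethyl)bicyclo[3.3.1]non-3-ene-2,9-dione, via methyl enol ether 34 (not isolated)
Conditions: [Ph3PCH2OMe]Cl (4 equiv), KN(SiMe3)2 (3.8 equiv), THF, −78 → 0 °C; then 1 M aq. HCl/THF, 0 °C → rt
Reagents that add atoms: (methoxymethyl)triphenylphosphonium chloride COC[P+](c1ccccc1)(c1ccccc1)c1ccccc1.[Cl-]; water O
Why: Wittig methoxymethylenation followed by enol ether hydrolysis (one-carbon homologation), in which the first equivalent of ylide turns the enol into the inert triketonate, C9 is shielded by two quaternary carbons, addition to the aldehyde outruns enolisation in the cold, and C7 can no longer epimerise once it bears the alkenyl group.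

Step 20
Reactants: 35 homologated aldehyde
Product: 36 (1S,5S,7S,8R)-3-[3,4-bis(triisopropylsilyloxy)benzoyl]-4-hydroxy-8-methyl-1,5,7-tris(3-methylbut-2-enyl)-8-(4-methylpent-3-enyl)bicyclo[3.3.1]non-3-ene-2,9-dione
Conditions: [Ph3P(i-Pr)]I (4 equiv), n-BuLi (3.8 equiv), THF, 0 °C; 35, −78 °C → rt
Reagents that add atoms: isopropyltriphenylphosphonium iodide CC(C)[P+](c1ccccc1)(c1ccccc1)c1ccccc1.[I-]
Why: Wittig olefination with the isopropylidene ylide turns the unhindered aldehyde into the trisubstituted alkene of the prenyl group, the triketonate and C9 again being spectators.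

Step 21
Reactants: 36 bis-TIPS ether of the target
Product: 37 (1S,5S,7S,8R)-3-(3,4-dihydroxybenzoyl)-4-hydroxy-8-methyl-1,5,7-tris(3-methylbut-2-enyl)-8-(4-methylpent-3-enyl)bicyclo[3.3.1]non-3-ene-2,9-dione (CNP0108469.1)
Conditions: n-Bu4NF/AcOH (1:1, 3 equiv), THF, 0 °C, argon
Reagents that add atoms: none
Why: Fluoride cleavage of aryl silyl ethers, buffered with acetic acid so that no free catecholate is exposed to air and no acid strong enough for enol–prenyl cyclisation is present.

**Compound list**
1 | 5-bromo-2-methylpent-2-ene | CC(C)=CCCBr | starting material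
2 | methyl but-2-ynoate | CC#CC(=O)OC | starting material
3 | (4-methylpent-3-enyl)magnesium bromide | CC(C)=CCC[Mg]Br | intermediate (not isolated)
4 | (4-methylpent-3-enyl)copper | CC(C)=CCC[Cu] | intermediate (not isolated)
5 | methyl (2Z)-2-cuprio-3,7-dimethylocta-2,6-dienoate | COC(=O)/C([Cu])=C(\C)CCC=C(C)C | intermediate (not isolated)
6 | methyl (2Z)-2-iodo-3,7-dimethylocta-2,6-dienoate | COC(=O)/C(I)=C(\C)CCC=C(C)C | intermediate
7 | (2Z)-2-iodo-3,7-dimethylocta-2,6-dien-1-ol | OC/C(I)=C(\C)CCC=C(C)C | intermediate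
8 | (2Z)-2-iodo-3,7-dimethylocta-2,6-dienal | O=C/C(I)=C(\C)CCC=C(C)C | intermediate
9 | 2-[(1Z)-1-iodo-2,6-dimethylhepta-1,5-dienyl]-1,3-dioxolane | C1COC(O1)/C(I)=C(\C)CCC=C(C)C | intermediate
10 | alkenyllithium from 9 (lithium cis to homoprenyl) | C1COC(O1)/C([Li])=C(\C)CCC=C(C)C | intermediate (not isolated)
11 | (2E)-2-(1,3-dioxolan-2-yl)-3,7-dimethylocta-2,6-dien-1-ol | C1COC(O1)/C(CO)=C(\C)CCC=C(C)C | intermediate
12 | 2-[(2Z)-1-bromo-3,7-dimethylocta-2,6-dien-2-yl]-1,3-dioxolane | C1COC(O1)/C(CBr)=C(\C)CCC=C(C)C | intermediate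
13 | 2,2,6-trimethyl-1,3-dioxin-4-one | CC1=CC(=O)OC(C)(C)O1 | starting material
14 | 1-bromo-3-methylbut-2-ene (prenyl bromide) | CC(C)=CCBr | starting material
15 | lithium 2,2-dimethyl-6-methylidene-1,3-dioxin-4-olate | C=C1C=C(O[Li])OC(C)(C)O1 | intermediate (not isolated)
16 | 2,2-dimethyl-6-(4-methylpent-3-enyl)-1,3-dioxin-4-one | CC(C)=CCCC1=CC(=O)OC(C)(C)O1 | intermediate
17 | (5-methylhex-4-enoyl)ketene | CC(C)=CCCC(=O)C=C=O | intermediate (not isolated)
18 | 2,2,2-trifluoroethyl 7-methyl-3-oxooct-6-enoate | CC(C)=CCCC(=O)CC(=O)OCC(F)(F)F | intermediate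
19 | 2,2,2-trifluoroethyl 7-methyl-2-(3-methylbut-2-enyl)-3-oxooct-6-enoate (racemic) | CC(C)=CCCC(=O)C(CC=C(C)C)C(=O)OCC(F)(F)F | intermediate
20 | quaternary β-keto ester, (R) at C5, (E)-alkene, enal masked as dioxolane | CC(C)=CCC/C(C)=C(/C1OCCO1)C[C@](C(=O)OCC(F)(F)F)(CC=C(C)C)C(=O)CCC=C(C)C | intermediate
21 | 3,4-dihydroxybenzoic acid | O=C(O)c1ccc(O)c(O)c1 | starting material
22 | triisopropylsilyl 3,4-bis(triisopropylsilyloxy)benzoate | CC(C)[Si](C(C)C)(C(C)C)OC(=O)c1ccc(O[Si](C(C)C)(C(C)C)C(C)C)c(O[Si](C(C)C)(C(C)C)C(C)C)c1 | intermediate (not isolated)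
23 | 3,4-bis(triisopropylsilyloxy)benzoic acid | O=C(O)c1ccc(O[Si](C(C)C)(C(C)C)C(C)C)c(O[Si](C(C)C)(C(C)C)C(C)C)c1 | intermediate
24 | 1-[3,4-bis(triisopropylsilyloxy)benzoyl]imidazole | O=C(c1ccc(O[Si](C(C)C)(C(C)C)C(C)C)c(O[Si](C(C)C)(C(C)C)C(C)C)c1)n2ccnc2 | intermediate (not isolated)
25 | ethyl 3-[3,4-bis(triisopropylsilyloxy)phenyl]-3-oxopropanoate | CCOC(=O)CC(=O)c1ccc(O[Si](C(C)C)(C(C)C)C(C)C)c(O[Si](C(C)C)(C(C)C)C(C)C)c1 | intermediate
26 | ethyl {2-[3,4-bis(triisopropylsilyloxy)phenyl]-1,3-dioxolan-2-yl}acetate | CCOC(=O)CC1(OCCO1)c2ccc(O[Si](C(C)C)(C(C)C)C(C)C)c(O[Si](C(C)C)(C(C)C)C(C)C)c2 | intermediate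
27 | {2-[3,4-bis(triisopropylsilyloxy)phenyl]-1,3-dioxolan-2-yl}acetaldehyde | O=CCC1(OCCO1)c2ccc(O[Si](C(C)C)(C(C)C)C(C)C)c(O[Si](C(C)C)(C(C)C)C(C)C)c2 | intermediate
28 | lithium C9–C1 enolate of 20 | CC(C)=CCC/C(C)=C(/C1OCCO1)C[C@](C(=O)OCC(F)(F)F)(CC=C(C)C)C(O[Li])=CCC=C(C)C | intermediate (not isolated)
29 | aldol adduct, (R) at C5, mixture at C1 and C2 | CC(C)=CCC/C(C)=C(/C1OCCO1)C[C@](C(=O)OCC(F)(F)F)(CC=C(C)C)C(=O)C(CC=C(C)C)C(O)CC2(OCCO2)c3ccc(O[Si](C(C)C)(C(C)C)C(C)C)c(O[Si](C(C)C)(C(C)C)C(C)C)c3 | intermediate
30 | bis-dioxolane C9/C2 diketone, (R) at C5 | CC(C)=CCC/C(C)=C(/C1OCCO1)C[C@](C(=O)OCC(F)(F)F)(CC=C(C)C)C(=O)C(CC=C(C)C)C(=O)CC2(OCCO2)c3ccc(O[Si](C(C)C)(C(C)C)C(C)C)c(O[Si](C(C)C)(C(C)C)C(C)C)c3 | intermediate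
31 | acyclic tetracarbonyl chain with quaternary (R)-C5 and (E)-enal (C1 enolisable, no configuration) | CC(C)=CCC/C(C)=C(/C=O)C[C@](C(=O)OCC(F)(F)F)(CC=C(C)C)C(=O)C(CC=C(C)C)C(=O)CC(=O)c1ccc(O[Si](C(C)C)(C(C)C)C(C)C)c(O[Si](C(C)C)(C(C)C)C(C)C)c1 | intermediate (precursor of the key step)
32 | monocyclic aroyl trione (ring A closed, (S) at C5, enal intact) | CC(C)=CCC/C(C)=C(/C=O)C[C@]1(CC=C(C)C)C(=O)C(CC=C(C)C)C(=O)C(C(=O)c2ccc(O[Si](C(C)C)(C(C)C)C(C)C)c(O[Si](C(C)C)(C(C)C)C(C)C)c2)=C1O | intermediate (not isolated)
33 | bicyclic aroyl trione with endo C7 formyl group, (1S,5S,7S,8R) | CC(C)=CCC[C@]1(C)[C@@H](C=O)C[C@]2(CC=C(C)C)C(=O)[C@@]1(CC=C(C)C)C(=O)C(C(=O)c1ccc(O[Si](C(C)C)(C(C)C)C(C)C)c(O[Si](C(C)C)(C(C)C)C(C)C)c1)=C2O | intermediate (product of the key step)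
34 | C7 endo 2-methoxyvinyl compound (E/Z mixture) | CC(C)=CCC[C@]1(C)[C@@H](C=COC)C[C@]2(CC=C(C)C)C(=O)[C@@]1(CC=C(C)C)C(=O)C(C(=O)c3ccc(O[Si](C(C)C)(C(C)C)C(C)C)c(O[Si](C(C)C)(C(C)C)C(C)C)c3)=C2O | intermediate (not isolated)
35 | C7 endo 2-oxoethyl compound, (1S,5S,7R,8R) | CC(C)=CCC[C@]1(C)[C@@H](CC=O)C[C@]2(CC=C(C)C)C(=O)[C@@]1(CC=C(C)C)C(=O)C(C(=O)c3ccc(O[Si](C(C)C)(C(C)C)C(C)C)c(O[Si](C(C)C)(C(C)C)C(C)C)c3)=C2O | intermediate
36 | bis-TIPS ether of the target, (1S,5S,7S,8R) | CC(C)=CCC[C@]1(C)[C@@H](CC=C(C)C)C[C@]2(CC=C(C)C)C(=O)[C@@]1(CC=C(C)C)C(=O)C(C(=O)c3ccc(O[Si](C(C)C)(C(C)C)C(C)C)c(O[Si](C(C)C)(C(C)C)C(C)C)c3)=C2O | intermediate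
37 | CNP0108469.1, (1S,5S,7S,8R) | CC(C)=CCC[C@]1(C)[C@@H](CC=C(C)C)C[C@]2(CC=C(C)C)C(=O)[C@@]1(CC=C(C)C)C(=O)C(C(=O)c1ccc(O)c(O)c1)=C2O | target

Total step count: 21. Longest linear sequence: 14 steps (1–6, 10, 15–21).

**Steps most likely to fail**

Step 18.
- What may go wrong: acylation of the hindered ester may be too slow, so that C1 adds to the enal or to the formyl carbon while the chain is still open. The enal may lose its geometry through reversible hetero-conjugate addition. The endo aldehyde may equilibrate to the exo position.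
- Fallback: the cascade is given up and the two bonds are made in two separate, individually known operations with different activation. The fallback sets out from 31. MgCl2 and Et3N in MeCN at 0 °C close ring A alone by C-acylation of a magnesium-chelated 1,3-diketone. This enolate is too weak a donor for the hindered enal, and 32 is isolated as its enol after an acid wash.
- Ring B is then closed on purified 32 with CsOH·H2O and benzyltriethylammonium chloride in CH2Cl2 at −50 °C. This is the known ion-pair Michael closure of dearomatised acylphloroglucinols onto β,β-disubstituted enals, and it rejoins the route at 33.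
- Any material whose formyl group has gone exo is re-enolised with KN(SiMe3)2 at −78 °C and protonated kinetically with acetic acid.
- New compounds: none F0.

Step 10.
- What may go wrong: the ion pair may discriminate poorly between the faces of an acyclic enolate of ill-defined geometry. O-alkylation and slow loss of the activated ester may also intrude.
- Fallback: catalyst control is replaced by a covalently bound auxiliary. The fallback sets out from 19. Condensation with valine tert-butyl ester (enantiomer as required for (R)-20; BF3·OEt2 cat., benzene, reflux, removal of water) gives the chelated enamino ester F1.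
- Lithiation follows with LiN(i-Pr)2 in toluene. The added ligand (THF or HMPA) decides which face stays open. Alkylation with 12 at −78 → −40 °C gives the quaternary imine F2.
- An aqueous acetic acid/sodium acetate buffer hydrolyses the imine, releases the auxiliary and rejoins the route at 20.

Step 19.
- What may go wrong: the basic ylide may enolise the hindered endo aldehyde, with loss of the C7 configuration. The acid hydrolysis may trigger transannular capture or enol–prenyl cyclisation.
- Fallback: phosphorus ylides and aqueous acid are avoided altogether. The fallback sets out from 33. CH2=CHMgBr (3 equiv, THF, −78 °C) adds to the aldehyde to give the allylic alcohol F3.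
- Ac2O, DMAP and pyridine give the allylic acetate F4. The labile enol acetate that forms alongside reverts on methanol work-up.
- Formate reduction catalysed by zerovalent palladium (Pd2(dba)3, n-Bu3P, HCO2NH4) delivers hydride to the inner allyl terminus and gives the 7-allyl compound F5.
- Cross-metathesis with 2-methylbut-2-ene (second-generation Grubbs catalyst, CH2Cl2, 40 °C) then rejoins the route at 36. The other prenyl and homoprenyl groups only exchange identical isopropylidene ends.

**Further compounds**
F0 | step 18 | none | none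
F1 | step 10 | tert-butyl 2-{[1-(2,2,2-trifluoroethoxycarbonyl)-1-(3-methylbut-2-enyl)-6-methylhepta-1,5-dien-2-yl]amino}-3-methylbutanoate (enamino ester of 19; valine unit drawn without its configuration here and in F2) | CC(C)=CCCC(NC(C(C)C)C(=O)OC(C)(C)C)=C(CC=C(C)C)C(=O)OCC(F)(F)F
F2 | step 10 | C9 imine of 20 with valine tert-butyl ester, (R) at C5 | CC(C)=CCC/C(C)=C(/C1OCCO1)C[C@](C(=O)OCC(F)(F)F)(CC=C(C)C)C(CCC=C(C)C)=NC(C(C)C)C(=O)OC(C)(C)C
F3 | step 19 | C7 endo 1-hydroxyprop-2-enyl compound (carbinol epimers) | CC(C)=CCC[C@]1(C)[C@@H](C(O)C=C)C[C@]2(CC=C(C)C)C(=O)[C@@]1(CC=C(C)C)C(=O)C(C(=O)c3ccc(O[Si](C(C)C)(C(C)C)C(C)C)c(O[Si](C(C)C)(C(C)C)C(C)C)c3)=C2O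
F4 | step 19 | C7 endo 1-acetoxyprop-2-enyl compound | CC(C)=CCC[C@]1(C)[C@@H](C(OC(C)=O)C=C)C[C@]2(CC=C(C)C)C(=O)[C@@]1(CC=C(C)C)C(=O)C(C(=O)c3ccc(O[Si](C(C)C)(C(C)C)C(C)C)c(O[Si](C(C)C)(C(C)C)C(C)C)c3)=C2O
F5 | step 19 | C7 endo allyl compound | CC(C)=CCC[C@]1(C)[C@@H](CC=C)C[C@]2(CC=C(C)C)C(=O)[C@@]1(CC=C(C)C)C(=O)C(C(=O)c3ccc(O[Si](C(C)C)(C(C)C)C(C)C)c(O[Si](C(C)C)(C(C)C)C(C)C)c3)=C2O
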